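All runs stem from a simulated flask with made-up constants, and the scatter is random.

A leftover is what I reckon with here: the enzyme still free to work once the impurity has taken its share, one for one.

| flask | starting material | second substrate | enzyme | impurity | remark |
|---|---|---|---|---|---|
| Monday's | 0.012 M | 0.018 M | 1.2 µM | 0.47 µM | run made earlier |
| flask | 0.012 M | 0.0120 M | 1.2 µM | 0.47 µM |  |

Monday's run (percent of the starting material charged)

| time / s | target / % | starting material / % |
|---|---|---|
| 10.0 | 74.8 | 26.1 |
| 12.0 | 80.8 | 17.3 |
| 20.0 | 96.1 | 2.3 |
| 30.0 | 100.5 | 0.5 |
| 50.0 | 100.6 | 0 |

(scatter of a reading: 0.5 percentage points)

- apparent order in second substrate when 30% of the starting material are converted (percent change of the rate of making target for one percent more second substrate charged)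
- apparent order in enzyme when 30% of the starting material are converted (percent change of the rate of making target for one percent more enzyme charged)

- steps under discussion: starting material + enzyme <-> starting complex; second substrate + starting complex <-> ternary complex; ternary complex -> enzyme + target; enzyme + impurity -> spent catalyst
- no earlier run changes the charge of enzyme; that part of a forecast is a guess
- no earlier run changes the charge of second substrate; that part of a forecast is a guess

Two things seem not to go together in this flask. The impurity is 0.00392% of the starting material, and Monday's run, with the same charges of enzyme and impurity, still reached 100.6% target by 50.0 s. Yet I expect one percent more enzyme to raise the rate by more than one percent, which a catalyst is not supposed to do.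

The impurity has to be held against the enzyme, not against the starting material. It is the limiting reagent of its own step, being less than the enzyme. If that step is over before the flask reaches 30% conversion, then

enzyme charged − impurity charged = 0.730 µM

This is the working enzyme, the charge of enzyme less the charge of impurity. Monday's run has the same working enzyme, and its last target readings stand at the full charge of starting material, within their scatter. Extra enzyme adds to the working enzyme in full while the impurity stays as it was, so if the rate goes with the working enzyme,

order in enzyme = enzyme charged / working enzyme = 1.64

No earlier run changes the enzyme charge, so this remains my guess.

The forecast gives 1.55 for the enzyme, a little less than my figure, within 1.05 to 1.7, calling that figure "partly a guess", and 0.25 for the second substrate, within 0.05 to 0.6.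

The flask gives 1.6 for the enzyme and 0.96 for the second substrate.

    starting material + enzyme ⇌ starting complex (K = 910 /M, k = 6.20 × 10⁵ /M/s)
    second substrate + starting complex ⇌ ternary complex (K = 92.0 /M, k = 2.80 × 10⁵ /M/s)
    ternary complex → enzyme + target (k = 7500 /s)
    enzyme + impurity → spent catalyst (k = 1.80 × 10⁷ /M/s)

At the start of this flask, enzyme goes into starting complex 880 times faster than into spent catalyst, counting the forward rate of the reversible step alone, and still spent catalyst stands at 39.2% of the catalyst charged by 0.0669 min, the same as impurity over enzyme charged, 39.2%. The working enzyme of 0.730 µM is 60.8% of the charge, and in this flask free enzyme stands at 60.6% of the catalyst charged at 30.0 min.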